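The constants used here are made up; the rest is arithmetic.

A small charge of partner, less than the substrate charge, goes into this flask, so I keep my books on the partner, the limiting reagent.

substrate 20 mM (fed, over 15 min); partner 10.0 mM; free catalyst 2.0 mM; time 12 h

    partner + catalyst intermediate A → catalyst intermediate B (k1 = 2.1 M⁻¹ s⁻¹)
    catalyst intermediate B → catalyst intermediate C (k2 = 0.021 s⁻¹)
    crystals ⇌ released group, rate k3*(cs3 - [released group]) while solid is left; crystals form when [released group] > cs3 (cs3 = 14 mM, k3 = 0.028 s⁻¹)
    catalyst intermediate D → free catalyst + target (k4 = 0.0043 s⁻¹)
    catalyst intermediate C ⇌ released group + catalyst intermediate D (K5 = 0.22 M, k5 = 0.63 s⁻¹)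
    substrate + free catalyst → catalyst intermediate A (k6 = 1.6 M⁻¹ s⁻¹)
    substrate ⇌ dormant form (K7 = 2.7, k7 = 0.0024 s⁻¹)

- released group is meant together with its crystals
- solid, in amounts per volume of the solution: crystals
- the reaction counts as stopped when no species that holds the substrate changes by six tenths of a point or more over the second half of the time
- what has gone from substrate into another species counts as reacted, even if it can come back
- run time (flask): 12 h

- the state of affairs at 12 h: stopped, and by what, or still going (all of the substrate has reacted / the partner has run out first / no working catalyst is left / it is still moving)
- how much of the substrate has reacted by 12 h
- how much target there is at 12 h, in percent of the substrate charged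

1. Each partner passes through intermediates B, C and D and leaves as one target and one released group. The target entry in this flask can therefore reach 50.0% of the substrate charge.

2. Does the partner get that far? At full partner, intermediate A reacts at 0.0210 s⁻¹, faster than intermediate D releases target at 0.0043 s⁻¹, so I expect intermediate D to hold more of the catalyst than intermediate A at first. But the first rate falls with the partner and crosses 0.0043 s⁻¹ at 20.5% of the partner's charge. Below that the catalyst waits at A, and the partner decays pseudo-first-order with a half-life of 2.75 min. The time allows 262 such half-lives, so I close the partner's account.

3. The released group can reach 71.4% of its solubility, so I enter no crystals. It reaches 4.55% of the equilibrium constant, so I enter no lasting return through intermediate C.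

4. Substrate exceeds what target and catalyst can take, so the freed catalyst binds one more substrate and rests as intermediate A, its resting state. That entry is 10.0% of the substrate charge.

5. That leaves 40.0%. Substrate and dormant form relax with a half-life of 0.0585 h, short against the time, so this remainder splits one part substrate to 2.7 parts dormant form.

6. The free remainder is therefore 10.8%: the free remainder, meaning the substrate charge less the target and the catalyst's hold, divided by 3.70. Conversion in this flask is 89.2%, and I expect target at 50.0%, with the partner's account closed.

The forecast gives the partner has run out first, 89.2% and 50%, saying “the target stops at 10 mM (50%)”.

The flask gives the partner has run out first, 89.2% and 50.0%.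

In this flask at 12.0 h, partner stands at 0% of its charge and substrate at 10.8%, against my free remainder of 10.8%. The neighbouring flask charges 2.5 mM of partner, all else as in this recipe. Its books give target 12.5%, a catalyst hold of 10.0%, and a free remainder of 20.9%, hence conversion 79.1%. Simulated, the neighbouring flask holds 10.0% as intermediate A and 12.5% as target, with conversion 79.1% and substrate 20.9%.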